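**Plan**

- Numbering of the target: O1–O2–C3(CH3)(chain)–C4–C4a(CH3)–O5–C6(=O)–C7–C7a(H)–O1. The retrosynthesis cuts first C3–CH3 (peroxycarbenium ion plus methyl donor). It then cuts both C–O bonds of the peroxide (O2–C3 and O1–C7a): O2 is taken out and C3 is joined to C7a, which gives a lactone-fused cyclobutanol. Next come C3–chain (organocerium plus cyclobutanone), the C6 carbonyl (oxolane to lactone) and the cyclobutanone (dichloroketene plus 5-methyl-2,3-dihydrofuran).
- Enabling feature: the peroxide ring is O1–O2 bridged by the four-carbon chain C3–C4–C4a–C7a. C3 sits at the ketone (hemiperketal) level and C7a is a secondary carbon held in the lactone ring. These four carbons are exactly the ring of a ketene/enol ether [2+2] adduct.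
- Forward order: [2+2] gives the oxolane-fused cyclobutanone; the oxolane is oxidised to the lactone; the chain is added to the C=O; the four-membered carbocycle is expanded by O2 to the 1,2-dioxane; the methyl group comes last.
- Stereochemistry: the cis ring fusion comes from the suprafacial [2+2]. The absolute configuration (C4a, kept to the end) comes from a CBS kinetic resolution of the cyclobutanone. C7a is re-formed cis to C4a–O by ring closure in the key step. C3 is set by axial methyl delivery cis to the lactone oxygen.

Key step: step 7

Remark: compounds 4–6 are racemates whose SMILES show one enantiomer; 15 and 16 are mixtures at the hemiperketal carbon, which step 9 rebuilds.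

**Step 1**
Reactants: 1 5-methyl-2,3-dihydrofuran; 2 trichloroacetyl chloride
Product: 4 (±)-cis-7,7-dichloro-1-methyl-2-oxabicyclo[3.2.0]heptan-6-one, via dichloroketene 3 (not isolated)
Conditions: Zn–Cu couple, Et2O, 25–35 °C, slow addition of 2
Reagents that add atoms: none
Why: Ketene–alkene [2+2] cycloaddition of dichloroketene (made by zinc dehalogenation of 2) with a cyclic enol ether; the ketene carbonyl carbon bonds to the nucleophilic β-carbon and CCl2 to the oxygen-bearing carbon, and suprafacial addition to the ring alkene fixes the cis fusion (racemic).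

**Step 2**
Reactants: 4
Product: 5 (±)-cis-1-methyl-2-oxabicyclo[3.2.0]heptan-6-one
Conditions: Zn dust, AcOH, 20–60 °C
Reagents that add atoms: none
Why: Zinc reductive dechlorination of the α,α-dichloroketone, the standard follow-up for dichloroketene adducts of enol ethers; no stereocentre is touched.

**Step 3**
Reactants: 5
Product: 6 (±)-cis-1-methyl-2-oxabicyclo[3.2.0]heptane-3,6-dione
Conditions: RuCl3·xH2O (cat.), NaIO4, CCl4/MeCN/H2O, 25 °C
Reagents that add atoms: sodium periodate, [Na+].[O-]I(=O)(=O)=O (oxygen passed on through RuO4); water, O (may supply the carbonyl oxygen)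
Why: RuO4 oxidation of a cyclic ether to the lactone; the only O–CH2 group is C3, because the other ether carbon is quaternary, and the cyclobutanone is inert to RuO4.

**Step 4**
Reactants: 6
Product: 7 (1S,5S)-1-methyl-2-oxabicyclo[3.2.0]heptane-3,6-dione (recovered ketone)
Conditions: (R)-Me-CBS (10 mol %), BH3·SMe2 (0.6 equiv), THF, −30 °C, stopped near 55–60 % conversion; chromatography
Reagents that add atoms: none
Why: Kinetic resolution by CBS reduction: with the ring-fusion CH as the large flank and CH2 as the small one, the (R)-catalyst should deliver hydride to the open exo face of the (1R,5R) ketone only, so its endo alcohol is separated and (1S,5S)-7 is recovered enantioenriched; this sets the absolute configuration of the quaternary carbon that becomes C4a.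

**Step 5**
Reactants: 8 1,12-dibromododecane (3 equiv); 9 phenylmagnesium bromide
Product: 10 (12-bromododecyl)benzene
Conditions: Li2CuCl4 (cat.), THF, 0 °C
Reagents that add atoms: none
Why: Copper-catalysed coupling of an aryl Grignard reagent with a primary alkyl bromide; the excess of dibromide should hold it at mono-substitution.

**Step 6**
Reactants: 7; 10
Product: 13 (1S,5R,6R)-6-hydroxy-1-methyl-6-(12-phenyldodecyl)-2-oxabicyclo[3.2.0]heptan-3-one, via (12-phenyldodecyl)magnesium bromide 11 (not isolated), via dichloro(12-phenyldodecyl)cerium 12 (not isolated)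
Conditions: 10, Mg, THF; anhydrous CeCl3, THF, −78 °C; then 7, −78 °C; AcOH quench at −78 °C
Reagents that add atoms: none
Why: Organocerium 1,2-addition to the strained, enolisable cyclobutanone in preference to the lactone; attack from the convex face should put the chain exo (this carbinol centre is erased in step 7), and the cold quench keeps the endo alkoxide from adding to the lactone carbonyl (acyl transfer to the new tertiary oxygen).

**Step 7**
Reactants: 13
Product: 15 (4aS,7aS)-3-hydroxy-4a-methyl-3-(12-phenyldodecyl)tetrahydrofuro[3,2-c][1,2]dioxin-6(3H)-one, via hydroperoxy ketone 14 (not isolated)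
Conditions: Co(acac)2 (20 mol %), O2 (1 atm), EtOH, 40 °C
Reagents that add atoms: dioxygen, O=O
Why: Co(II) and O2 should convert the tertiary cyclobutanol into a cobalt(III) alkoxide that homolyses to the alkoxy radical; strain-driven β-scission then breaks the bond from the carbinol carbon to the ring-fusion CH (secondary radical, preferred over the primary radical on the CH2 side) and unveils the long-chain ketone. The carbon radical captures triplet O2, the peroxyl radical is reduced to hydroperoxide 14, and its OOH adds to the ketone, so that O–O has been inserted into one C–C bond of the four-membered carbocycle (two-atom ring expansion to the 1,2-dioxane). The closest known reaction is of exactly this type, the aerobic Co(acac)2 ring expansion of cyclobutanols to 1,2-dioxan-3-ols (four-ring counterpart of the cyclopropanol to 1,2-dioxolan-3-ol oxygenation), with tertiary carbinols the slower substrates. The dioxane ring closes by 6-exo-trig hemiperketalisation of the hydroperoxide on the C=O. The new stereocentre C7a arises in the O2 capture and is cis-fused to the (S)-configured C4a only when O2 enters on the face of the oxoalkyl arm; the hemiperketal carbon C3 forms as anomers and is erased in step 9. The step needs regioselective β-scission (secured by radical stability) and syn O2 capture, for which the methyl and CH2 groups on C4a offer little bias, so the C7a epimer is expected as a separable by-product.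

**Step 8**
Reactants: 15
Product: 16 (4aS,7aS)-4a-methyl-6-oxo-3-(12-phenyldodecyl)hexahydrofuro[3,2-c][1,2]dioxin-3-yl acetate
Conditions: Ac2O, pyridine, DMAP (cat.), CH2Cl2, 0 °C
Reagents that add atoms: acetic anhydride, CC(=O)OC(C)=O
Why: Acylation of the hemiperketal hydroxyl, as practised on 1,2-dioxan-3-ols and 1,2-dioxolan-3-ols before Lewis acid substitution; it should give the ionisable peroxyketal acetate as an anomeric mixture.

**Step 9**
Reactants: 16
Product: 17 plakortolide L, (3S,4aS,7aS)-3,4a-dimethyl-3-(12-phenyldodecyl)tetrahydrofuro[3,2-c][1,2]dioxin-6(3H)-one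
Conditions: AlMe3 (3 equiv), CH2Cl2, −78 to −40 °C; Rochelle salt work-up
Reagents that add atoms: trimethylaluminium, C[Al](C)C
Why: Proposed new method: AlMe3 should act as Lewis acid and methyl donor, ionising the tertiary peroxyketal acetate to the cyclic peroxycarbenium ion (the ion of the known Hosomi–Sakurai and Mukaiyama substitutions of 3-acetoxy-1,2-dioxanes) and transferring methyl from the acetoxy-aluminate ion pair; the closest known reactions are AlMe3 methylations of anomeric acetates and fluorides, including endoperoxide-bearing trioxane lactol derivatives; methyl should enter axially on the half-chair that keeps C4a–O pseudoaxial, cis to the lactone oxygen and to the C7a substituent and trans to the 4a-methyl (half-chair model of six-ring oxocarbenium ions, 3,6-cis rule of 1,2-dioxanyl cations), which is the (3S) configuration.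

**Compound list**

1 | 5-methyl-2,3-dihydrofuran | CC1=CCCO1 | starting material
2 | trichloroacetyl chloride | ClC(=O)C(Cl)(Cl)Cl | starting material
3 | dichloroketene | ClC(Cl)=C=O | intermediate (not isolated)
4 | (±)-cis-7,7-dichloro-1-methyl-2-oxabicyclo[3.2.0]heptan-6-one (racemate) | O=C1C(Cl)(Cl)[C@]2(C)OCC[C@@H]21 | intermediate
5 | (±)-cis-1-methyl-2-oxabicyclo[3.2.0]heptan-6-one (racemate) | O=C1C[C@]2(C)OCC[C@@H]21 | intermediate
6 | (±)-cis-1-methyl-2-oxabicyclo[3.2.0]heptane-3,6-dione (racemate) | O=C1C[C@]2(C)OC(=O)C[C@@H]21 | intermediate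
7 | (1S,5S)-1-methyl-2-oxabicyclo[3.2.0]heptane-3,6-dione | O=C1C[C@]2(C)OC(=O)C[C@@H]21 | intermediate
8 | 1,12-dibromododecane | BrCCCCCCCCCCCCBr | starting material
9 | phenylmagnesium bromide | Br[Mg]c1ccccc1 | starting material
10 | (12-bromododecyl)benzene | BrCCCCCCCCCCCCc1ccccc1 | intermediate
11 | (12-phenyldodecyl)magnesium bromide | Br[Mg]CCCCCCCCCCCCc1ccccc1 | intermediate (not isolated)
12 | dichloro(12-phenyldodecyl)cerium | Cl[Ce](Cl)CCCCCCCCCCCCc1ccccc1 | intermediate (not isolated)
13 | (1S,5R,6R)-6-hydroxy-1-methyl-6-(12-phenyldodecyl)-2-oxabicyclo[3.2.0]heptan-3-one (OH endo, chain exo) | O[C@]1(CCCCCCCCCCCCc2ccccc2)C[C@]2(C)OC(=O)C[C@@H]21 | intermediate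
14 | (4S,5S)-4-hydroperoxy-5-methyl-5-(2-oxo-14-phenyltetradecyl)oxolan-2-one | O=C(CCCCCCCCCCCCc1ccccc1)C[C@]1(C)OC(=O)C[C@@H]1OO | intermediate (not isolated)
15 | (4aS,7aS)-3-hydroxy-4a-methyl-3-(12-phenyldodecyl)tetrahydrofuro[3,2-c][1,2]dioxin-6(3H)-one (anomers at C3) | OC1(CCCCCCCCCCCCc2ccccc2)C[C@]2(C)OC(=O)C[C@@H]2OO1 | intermediate
16 | (4aS,7aS)-4a-methyl-6-oxo-3-(12-phenyldodecyl)hexahydrofuro[3,2-c][1,2]dioxin-3-yl acetate (anomers at C3) | CC(=O)OC1(CCCCCCCCCCCCc2ccccc2)C[C@]2(C)OC(=O)C[C@@H]2OO1 | intermediate
17 | plakortolide L, (3S,4aS,7aS)-3,4a-dimethyl-3-(12-phenyldodecyl)tetrahydrofuro[3,2-c][1,2]dioxin-6(3H)-one | C[C@]1(CCCCCCCCCCCCc2ccccc2)C[C@]2(C)OC(=O)C[C@@H]2OO1 | target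

**Step count**

Total steps: 9. Longest linear sequence: 8 (steps 1–4 and 6–9); step 5 prepares the side-chain bromide.

**Steps most likely to fail**

Step 9 (bears the label "Proposed new method:"). The organoaluminium may reduce or cleave the O–O bond, or attack the lactone, faster than it ionises the acetate. Methyl transfer may also be less face-selective than with silicon nucleophiles. The fallback sets out from 16 and comes back at 17. A TMSOTf-catalysed Mukaiyama-type substitution with 1-(tert-butoxy)-1-(trimethylsilyloxy)ethene, a known C–C bond formation on acetoxy peroxyketals with the same facial course, should give tert-butyl 2-[(3S,4aS,7aS)-4a-methyl-6-oxo-3-(12-phenyldodecyl)hexahydrofuro[3,2-c][1,2]dioxin-3-yl]acetate F1. TFA in CH2Cl2 should free the corresponding acetic acid F2. Coupling with N-hydroxypyridine-2-thione gives the Barton ester F3 (not isolated), and photolysis with t-BuSH (Barton reductive decarboxylation) should turn CH2CO2H into the C3 methyl group of 17.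

Step 7. The alkoxy radical may form slowly from the hindered tertiary carbinol, and O2 capture at the lactone radical may show poor facial selectivity. The fallback sets out from 13 and comes back at 15; it introduces the peroxide by polar steps. Silver-catalysed ring-opening bromination (AgNO3, K2S2O8, NBS) should give (5S)-4-bromo-5-methyl-5-(2-oxo-14-phenyltetradecyl)oxolan-2-one F4. Et3N should eliminate HBr to (S)-5-methyl-5-(2-oxo-14-phenyltetradecyl)furan-2(5H)-one F5. H2O2·urea with an acid catalyst, then Et2NH in CF3CH2OH, should form the hydroperoxy hemiketal and close it by intramolecular oxa-Michael addition. The ring closure enforces the cis fusion and gives 15.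

Step 4. The rate difference between the two enantiomers in the CBS reduction may be too small (weak large/small discrimination of the two α-carbons), which would leave ketone of low enantiopurity. The fallback sets out from 5 and comes back at 7. NaBH4 (exo attack) should give racemic endo-1-methyl-2-oxabicyclo[3.2.0]heptan-6-ol F6. Lipase-catalysed acylation (Burkholderia cepacia lipase, vinyl acetate) should, by the usual empirical rule for secondary alcohols, acylate the (6R) enantiomer to (1S,5R,6R)-1-methyl-2-oxabicyclo[3.2.0]heptan-6-yl acetate F7, which is separated from the unreacted alcohol. K2CO3 in MeOH should give (1S,5R,6R)-1-methyl-2-oxabicyclo[3.2.0]heptan-6-ol F8. RuCl3/NaIO4 should then oxidise the carbinol to the ketone and the oxolane CH2 to the lactone in one operation, giving 7.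

**Further compounds**

F1 | step 9 | tert-butyl 2-[(3S,4aS,7aS)-4a-methyl-6-oxo-3-(12-phenyldodecyl)hexahydrofuro[3,2-c][1,2]dioxin-3-yl]acetate | CC(C)(C)OC(=O)C[C@]1(CCCCCCCCCCCCc2ccccc2)C[C@]2(C)OC(=O)C[C@@H]2OO1
F2 | step 9 | 2-[(3S,4aS,7aS)-4a-methyl-6-oxo-3-(12-phenyldodecyl)hexahydrofuro[3,2-c][1,2]dioxin-3-yl]acetic acid | OC(=O)C[C@]1(CCCCCCCCCCCCc2ccccc2)C[C@]2(C)OC(=O)C[C@@H]2OO1
F3 | step 9 | 2-thioxopyridin-1(2H)-yl 2-[(3S,4aS,7aS)-4a-methyl-6-oxo-3-(12-phenyldodecyl)hexahydrofuro[3,2-c][1,2]dioxin-3-yl]acetate (Barton ester) | S=C1C=CC=CN1OC(=O)C[C@]2(CCCCCCCCCCCCc3ccccc3)C[C@]3(C)OC(=O)C[C@@H]3OO2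
F4 | step 7 | (5S)-4-bromo-5-methyl-5-(2-oxo-14-phenyltetradecyl)oxolan-2-one (epimers at C4) | O=C(CCCCCCCCCCCCc1ccccc1)C[C@]1(C)OC(=O)CC1Br
F5 | step 7 | (S)-5-methyl-5-(2-oxo-14-phenyltetradecyl)furan-2(5H)-one | O=C(CCCCCCCCCCCCc1ccccc1)C[C@]1(C)OC(=O)C=C1
F6 | step 4 | (±)-endo-1-methyl-2-oxabicyclo[3.2.0]heptan-6-ol (racemate, one enantiomer shown) | O[C@@H]1C[C@]2(C)OCC[C@@H]21
F7 | step 4 | (1S,5R,6R)-1-methyl-2-oxabicyclo[3.2.0]heptan-6-yl acetate | CC(=O)O[C@@H]1C[C@]2(C)OCC[C@@H]21
F8 | step 4 | (1S,5R,6R)-1-methyl-2-oxabicyclo[3.2.0]heptan-6-ol | O[C@@H]1C[C@]2(C)OCC[C@@H]21
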